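## Retrosynthetic overview

1. The three ester C–O bonds are made one per step, each by a Mitsunobu inversion of 6-epi-incarvilline 43: first at the ring C3 acid (28), then at the quaternary C1 acid (45), last at the side-chain acid (53). The phenol is unmasked at the end.
2. The three carboxyls are kept apart as the aminoquinoline amide (C3), an allyl ester (C1) and a 2-(trimethylsilyl)ethyl enoate (side chain). The side chain comes from a B-alkyl Suzuki coupling with an E enol triflate, the aryl group from an aminoquinoline-directed C–H arylation cis to the amide.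
3. The cyclobutane is the first ring formed, by a TiCl2(OiPr)2/TADDOL-catalysed asymmetric [2+2] cycloaddition; a temporary cis-fused γ-lactone then fixes the methyl-bearing quaternary carbon.
4. 6-epi-Incarvilline: the cyclopentane comes from a meso cyclopentenediol diacetate desymmetrised by a lipase; the piperidine ring is closed by a reductive Heck cyclisation, followed by face-selective hydrogenation.
5. Ring order: cyclobutane (step 2) → lactone (step 4, reopened in step 13); preformed cyclopentene → piperidine (step 29).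

Assumption: the target is the stereoisomer exactly as encoded in the SMILES, and the TADDOL enantiomer in step 2 is taken as the one that gives adduct 6 as drawn. In the cyclobutane-1,3-dicarboxylate names, C1 is the methyl-bearing carbon and C4 the aryl-bearing carbon.

## Part A – cyclobutane core

Step 1
Reactants: 1 monomethyl fumarate; 2 1,3-oxazolidin-2-one
Product: 4 methyl (E)-4-oxo-4-(2-oxo-1,3-oxazolidin-3-yl)but-2-enoate, via mixed pivalic anhydride 3 (not isolated)
Conditions: PivCl, Et3N, THF, −20 °C; then 2, LiCl, rt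
Reagents that add atoms: none
Why: Mixed-anhydride N-acylation of the oxazolidinone activates the acid without touching the methyl ester or the E alkene; no stereocentre is formed.

Step 2
Reactants: 4; 5 1,1-bis(methylsulfanyl)ethene
Product: 6 methyl (1S,2S)-3,3-bis(methylsulfanyl)-2-(2-oxo-1,3-oxazolidine-3-carbonyl)cyclobutane-1-carboxylate
Conditions: TiCl2(OiPr)2 (10 mol%), TADDOL diol (2-methyl-2-phenyl-α,α,α',α'-tetraphenyl-1,3-dioxolane-4,5-dimethanol, 11 mol%), 4 Å MS, toluene/petroleum ether, 0 °C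
Reagents that add atoms: none
Why: Narasaka-type asymmetric [2+2] cycloaddition catalysed by a tetravalent titanium TADDOLate: the CH2 of the ketene dithioacetal adds to the β-carbon of the chelated imide on the face left open by the diolate and the thionium closes on the titanium enolate, so the trans arrangement of the fumarate is kept and both ring stereocentres are set by the catalyst.

Step 3
Reactants: 6
Product: 7 methyl (1S,2S)-2-(hydroxymethyl)-3,3-bis(methylsulfanyl)cyclobutane-1-carboxylate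
Conditions: NaBH4, THF/H2O (4:1), 0 °C → rt
Reagents that add atoms: none
Why: Chemoselective borohydride reduction of the activated N-acyloxazolidinone to the primary alcohol leaves the methyl ester and dithioacetal intact, and the trans hydroxy ester cannot lactonise.

Step 4
Reactants: 7
Product: 9 (1R,5S)-6,6-bis(methylsulfanyl)-3-oxabicyclo[3.2.0]heptan-2-one, via cis-hydroxy ester 8 (not isolated)
Conditions: KOtBu (0.5 equiv), THF/t-BuOH, 0 °C → rt; AcOH quench
Reagents that add atoms: none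
Why: Base-mediated ester epimerisation with lactonisation as the sink: only the cis epimer 8 can close to the cis-fused γ-lactone, which fixes the carboxyl-bearing carbon cis to the CH2O arm.

Step 5
Reactants: 9
Product: 11 (1R,5S)-1-methyl-6,6-bis(methylsulfanyl)-3-oxabicyclo[3.2.0]heptan-2-one, via lithium lactone enolate 10 (not isolated)
Conditions: LiN(iPr)2 (1.15 equiv), THF, −78 °C; MeI, −78 → −40 °C
Reagents that add atoms: iodomethane, CI
Why: Enolate alkylation at the ring-fusion carbon: the cis-fused bicyclic lactone can take the methyl group only on the exo face, so the quaternary centre is set with C=O cis to the CH2O arm.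

Step 6
Reactants: 11
Product: 12 (1R,5S)-1-methyl-3-oxabicyclo[3.2.0]heptane-2,6-dione
Conditions: PhI(O2CCF3)2 (1.5 equiv), MeCN/H2O (9:1), 0 °C → rt
Reagents that add atoms: water, O
Why: Oxidative dithioacetal hydrolysis with a hypervalent iodine reagent unmasks the cyclobutanone under near-neutral conditions that spare the lactone.

Step 7
Reactants: 12
Product: 13 (1R,5S)-6-(methoxymethylidene)-1-methyl-3-oxabicyclo[3.2.0]heptan-2-one (E/Z mixture)
Conditions: Ph3P(CH2OMe)Cl, KN(SiMe3)2, THF, −78 → 0 °C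
Reagents that add atoms: (methoxymethyl)triphenylphosphonium chloride, COC[P+](c1ccccc1)(c1ccccc1)c1ccccc1.[Cl-]
Why: Wittig methoxymethylenation; the cyclobutanone is strongly electrophilic and poorly enolisable, so olefination outruns β-elimination of the lactone oxygen.

Step 8
Reactants: 13
Product: 14 (1R,5S,6R)-1-methyl-2-oxo-3-oxabicyclo[3.2.0]heptane-6-carbaldehyde (6-exo)
Conditions: 2 M HCl, THF, 40 °C
Reagents that add atoms: water, O
Why: Acidic enol-ether hydrolysis gives the homologated aldehyde, and the acid equilibrates C6 through the enol to the exo isomer, trans to the CH2O arm and off the concave face.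

Step 9
Reactants: 14
Product: 15 (1R,5S,6R)-1-methyl-2-oxo-3-oxabicyclo[3.2.0]heptane-6-carboxylic acid
Conditions: NaClO2, NaH2PO4, 2-methylbut-2-ene, t-BuOH/H2O, 0 °C → rt
Reagents that add atoms: sodium chlorite, [Na+].[O-]Cl=O
Why: Pinnick oxidation converts the aldehyde to the acid without epimerising the α-centre.

Step 10
Reactants: 15; 16 quinolin-8-amine
Product: 18 (1R,5S,6R)-1-methyl-2-oxo-N-(quinolin-8-yl)-3-oxabicyclo[3.2.0]heptane-6-carboxamide, via acid chloride 17 (not isolated)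
Conditions: (COCl)2, DMF (cat.), CH2Cl2, 0 °C → rt; then 16, Et3N, DMAP (cat.), CH2Cl2
Reagents that add atoms: none
Why: Acid chloride formation and amide coupling install the bidentate N,N-directing group, which later also serves as the protecting group of this carboxyl.

Step 11
Reactants: 19 4-iodo-2-methoxyphenol
Product: 20 4-iodo-2-methoxy-1-(methoxymethoxy)benzene
Conditions: MOMCl, iPr2NEt, CH2Cl2, 0 °C → rt
Reagents that add atoms: chloromethyl methyl ether, COCCl
Why: O-Alkylation protects the phenol as an acetal that survives base, palladium, fluoride and hydride chemistry and is removed by acid at the end.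

Step 12
Reactants: 18; 20
Product: 21 (1R,5S,6R,7R)-7-[3-methoxy-4-(methoxymethoxy)phenyl]-1-methyl-2-oxo-N-(quinolin-8-yl)-3-oxabicyclo[3.2.0]heptane-6-carboxamide
Conditions: Pd(OAc)2 (10 mol%), Ag2CO3 (1.5 equiv), PivOH (0.3 equiv), t-AmylOH, 110 °C
Reagents that add atoms: none
Why: Aminoquinoline-directed β-C(sp3)–H arylation (Daugulis type, divalent/tetravalent palladium cycle): the five-membered palladacycle forms only with the C7–H cis to the amide on the exo face, so the aryl group arrives cis to the C6 carboxamide and trans to the lactone.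

Step 13
Reactants: 21
Product: 23 prop-2-en-1-yl (1R,2S,3R,4R)-2-(hydroxymethyl)-4-[3-methoxy-4-(methoxymethoxy)phenyl]-1-methyl-3-[(quinolin-8-yl)carbamoyl]cyclobutane-1-carboxylate, via lithium hydroxy carboxylate 22 (not isolated)
Conditions: LiOH·H2O (1.1 equiv), THF/H2O, 0 °C → rt; evaporate, toluene azeotrope; allyl bromide (1.5 equiv), DMF, 0 °C → rt; used at once
Reagents that add atoms: lithium hydroxide, [Li+].[OH-]; allyl bromide, C=CCBr
Why: Lactone saponification followed by carboxylate O-alkylation: hydroxide opens the strained γ-lactone while the secondary aryl amide is inert, so the C3 carboxyl stays masked, the C1 carboxyl becomes an allyl ester and no stereocentre is touched.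

Step 14
Reactants: 23
Product: 24 prop-2-en-1-yl (1R,2S,3R,4R)-2-formyl-4-[3-methoxy-4-(methoxymethoxy)phenyl]-1-methyl-3-[(quinolin-8-yl)carbamoyl]cyclobutane-1-carboxylate
Conditions: Dess–Martin periodinane, NaHCO3, CH2Cl2, 0 °C → rt (run directly on fresh 23)
Reagents that add atoms: none
Why: Buffered Dess–Martin oxidation gives the aldehyde before the γ-hydroxy ester can relactonise, and the α-centre already has its more stable configuration.

Step 15
Reactants: 24
Product: 25 prop-2-en-1-yl (1S,2S,3S,4R)-2-ethenyl-4-[3-methoxy-4-(methoxymethoxy)phenyl]-1-methyl-3-[(quinolin-8-yl)carbamoyl]cyclobutane-1-carboxylate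
Conditions: Ph3PCH3Br (3.0 equiv), KN(SiMe3)2 (2.8 equiv), THF, −78 → 0 °C
Reagents that add atoms: methyltriphenylphosphonium bromide, C[P+](c1ccccc1)(c1ccccc1)c1ccccc1.[Br-]
Why: Wittig methylenation; one equivalent of ylide is spent on the amide N–H, the resulting amidate is inert, and the non-stabilised ylide reacts with the aldehyde but not with the hindered, non-enolisable allyl ester.

Step 16
Reactants: 25
Product: 26 prop-2-en-1-yl (1S,2S,3S,4R)-3-[(tert-butoxycarbonyl)(quinolin-8-yl)carbamoyl]-2-ethenyl-4-[3-methoxy-4-(methoxymethoxy)phenyl]-1-methylcyclobutane-1-carboxylate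
Conditions: Boc2O (3 equiv), DMAP (1 equiv), MeCN, 40 °C
Reagents that add atoms: di-tert-butyl dicarbonate, CC(C)(C)OC(=O)OC(=O)OC(C)(C)C
Why: N-Acylation twists the secondary amide out of conjugation and makes it cleavable under mild conditions.

Step 17
Reactants: 26
Product: 28 1-(prop-2-en-1-yl) hydrogen (1S,2S,3S,4R)-2-ethenyl-4-[3-methoxy-4-(methoxymethoxy)phenyl]-1-methylcyclobutane-1,3-dicarboxylate (free acid at C3), via lithium peroxycarboxylate 27 (not isolated)
Conditions: LiOH·H2O (2 equiv), 30% H2O2 (5 equiv), THF/H2O (3:1), 0 °C; Na2SO3; 1 M HCl to pH 3–4 at 0 °C, EtOAc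
Reagents that add atoms: hydrogen peroxide, OO
Why: Hydroperoxide cleaves the N-Boc amide at the acyl carbon (imide perhydrolysis), while the allyl ester on the quaternary carbon and the vinyl group are inert at 0 °C, so only the C3 carboxyl is set free.

## Part B – 6-epi-incarvilline

Step 18
Reactants: 29 cis-cyclopent-4-ene-1,3-diyl diacetate (meso)
Product: 30 (1R,4S)-4-hydroxycyclopent-2-en-1-yl acetate
Conditions: Novozym 435 (immobilised Candida antarctica lipase B), MeOH, MTBE, rt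
Reagents that add atoms: none
Why: A lipase (serine hydrolase) differentiates the enantiotopic acetates of the meso diester by enantioselective transesterification at the S carbinol carbon; this catalytic desymmetrisation sets the first stereocentres of the amino alcohol.

Step 19
Reactants: 30
Product: 31 (1R,4S)-4-[(tert-butyldimethylsilyl)oxy]cyclopent-2-en-1-yl acetate
Conditions: TBSCl, imidazole, DMF, rt
Reagents that add atoms: tert-butyldimethylsilyl chloride, CC(C)(C)[Si](C)(C)Cl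
Why: Silylation of the free hydroxyl marks the S carbinol carbon as the one that is kept.

Step 20
Reactants: 31
Product: 32 (1R,4S)-4-[(tert-butyldimethylsilyl)oxy]cyclopent-2-en-1-ol
Conditions: K2CO3 (0.2 equiv), MeOH, 0 °C → rt
Reagents that add atoms: none
Why: Base-catalysed transesterification removes the acetate without affecting the silyl ether.

Step 21
Reactants: 32
Product: 33 (S)-4-[(tert-butyldimethylsilyl)oxy]cyclopent-2-en-1-one
Conditions: Dess–Martin periodinane, NaHCO3, CH2Cl2, 0 °C → rt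
Reagents that add atoms: none
Why: Buffered oxidation of the allylic alcohol gives the enone without β-elimination of the silyloxy group.

Step 22
Reactants: 33
Product: 34 tert-butyldimethyl{[(1S,2S)-2-methyl-4-[(trimethylsilyl)oxy]cyclopent-3-en-1-yl]oxy}silane
Conditions: Me2CuLi (from MeLi and CuI), Me3SiCl, Et3N, Et2O/THF, −78 °C
Reagents that add atoms: lithium dimethylcuprate, [Li+].C[Cu-]C; chlorotrimethylsilane, C[Si](C)(C)Cl
Why: Cuprate conjugate addition anti to the bulky silyloxy group with in-situ silyl trapping of the regiodefined enolate; the methyl-bearing carbon is set trans to OTBS.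

Step 23
Reactants: 34
Product: 35 (2R,3S,4S)-4-[(tert-butyldimethylsilyl)oxy]-2-(hydroxymethyl)-3-methylcyclopentan-1-one
Conditions: 37% aq HCHO, Yb(OTf)3 (10 mol%), THF, rt
Reagents that add atoms: formaldehyde, C=O
Why: Lanthanide-triflate-catalysed aqueous Mukaiyama aldol with formaldehyde at the former enolate carbon, anti to the adjacent methyl group, which is also the thermodynamic α-configuration.

Step 24
Reactants: 35
Product: 36 (1R,2R,3S,4S)-4-[(tert-butyldimethylsilyl)oxy]-2-(hydroxymethyl)-3-methylcyclopentan-1-ol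
Conditions: LiBH(s-Bu)3 (2.3 equiv), THF, −78 °C; aqueous NH4Cl
Reagents that add atoms: none
Why: The bulky trialkylborohydride attacks the cyclopentanone from the face opposite the adjacent hydroxymethyl arm, giving the 1,2-cis alcohol needed for the regioselective syn elimination.

Step 25
Reactants: 36
Product: 37 [(1R,2R,4S,5S)-4-[(tert-butyldimethylsilyl)oxy]-2-hydroxy-5-methylcyclopentyl]methyl 4-methylbenzenesulfonate
Conditions: TsCl (1.05 equiv), Et3N, Me3N·HCl (cat.), CH2Cl2, 0 °C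
Reagents that add atoms: 4-methylbenzenesulfonyl chloride, Cc1ccc(S(=O)(=O)Cl)cc1
Why: Selective sulfonylation of the primary hydroxyl over the hindered secondary one.

Step 26
Reactants: 37
Product: 38 [(1R,4S,5S)-4-[(tert-butyldimethylsilyl)oxy]-5-methylcyclopent-2-en-1-yl]methyl 4-methylbenzenesulfonate
Conditions: Burgess reagent, toluene, 60 °C
Reagents that add atoms: none
Why: Burgess dehydration is a syn elimination; the carbinol oxygen is trans to the hydrogen on the arm-bearing carbon, so only the ring CH2 can lose its syn hydrogen and the alkene forms away from the side arm.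

Step 27
Reactants: 38
Product: 39 1-[(1R,4S,5S)-4-[(tert-butyldimethylsilyl)oxy]-5-methylcyclopent-2-en-1-yl]-N-methylmethanamine
Conditions: MeNH2 (33% in EtOH, excess), THF, 55 °C, sealed tube
Reagents that add atoms: methylamine, CN
Why: SN2 displacement of the primary tosylate by excess methylamine.

Step 28
Reactants: 39
Product: 40 2-bromo-N-{[(1R,4S,5S)-4-[(tert-butyldimethylsilyl)oxy]-5-methylcyclopent-2-en-1-yl]methyl}-N-methylprop-2-en-1-amine
Conditions: 2,3-dibromopropene (1.05 equiv), K2CO3, MeCN, rt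
Reagents that add atoms: 2,3-dibromoprop-1-ene, C=C(Br)CBr
Why: N-Alkylation by the allylic bromide; the vinylic bromide is inert to SN2.

Step 29
Reactants: 40
Product: 41 (4aR,6S,7S,7aR)-6-[(tert-butyldimethylsilyl)oxy]-2,7-dimethyl-4-methylideneoctahydro-1H-cyclopenta[c]pyridine
Conditions: Pd(OAc)2 (10 mol%), PPh3 (20 mol%), HCO2Na, Et4NCl, DMF, 80 °C
Reagents that add atoms: none
Why: Intramolecular reductive Heck reaction (6-exo carbopalladation, then formate reduction): the tether forces syn addition on its own face, giving the cis ring fusion, and the σ-alkylpalladium has no syn β-hydrogen, so hydride capture wins.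

Step 30
Reactants: 41
Product: 42 (4R,4aS,6S,7S,7aR)-6-[(tert-butyldimethylsilyl)oxy]-2,4,7-trimethyloctahydro-1H-cyclopenta[c]pyridine
Conditions: H2 (1 atm), PtO2, EtOH, rt
Reagents that add atoms: none
Why: Heterogeneous hydrogenation of the exocyclic alkene from the convex face (the face of H-4a) sets C4 with its hydrogen cis to H-4a.

Step 31
Reactants: 42
Product: 43 (4R,4aS,6S,7S,7aR)-2,4,7-trimethyloctahydro-1H-cyclopenta[c]pyridin-6-ol (6-epi-incarvilline)
Conditions: Bu4NF, THF, rt → 40 °C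
Reagents that add atoms: none
Why: Fluoride desilylation frees the secondary alcohol with its configuration unchanged.

## Part C – union and side chain

Step 32
Reactants: 28; 43 (1.2 equiv)
Product: 44 1-(prop-2-en-1-yl) 3-[(4R,4aS,6R,7S,7aR)-2,4,7-trimethyloctahydro-1H-cyclopenta[c]pyridin-6-yl] (1S,2S,3S,4R)-2-ethenyl-4-[3-methoxy-4-(methoxymethoxy)phenyl]-1-methylcyclobutane-1,3-dicarboxylate
Conditions: PPh3 (1.5 equiv), DIAD (1.5 equiv), THF, 0 °C → rt
Reagents that add atoms: none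
Why: Mitsunobu esterification: the C3 carboxylate displaces the activated C6 oxygen of 43 with inversion (6S → 6R), and the acid stereocentre is not involved because the carboxylate oxygen is the nucleophile.

Step 33
Reactants: 44
Product: 45 3-[(4R,4aS,6R,7S,7aR)-2,4,7-trimethyloctahydro-1H-cyclopenta[c]pyridin-6-yl] hydrogen (1S,2S,3S,4R)-2-ethenyl-4-[3-methoxy-4-(methoxymethoxy)phenyl]-1-methylcyclobutane-1,3-dicarboxylate (free acid at C1)
Conditions: Pd(PPh3)4 (5 mol%), morpholine (5 equiv), THF, rt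
Reagents that add atoms: none
Why: Tsuji–Trost deallylation: zerovalent palladium ionises the allyl ester at the allyl carbon, so the hindrance of the quaternary acyl centre does not matter, and morpholine traps the π-allyl; the vinyl group, the incarvillyl ester and the MOM ether are untouched.

Step 34
Reactants: 45; 43 (1.3 equiv)
Product: 46 bis[(4R,4aS,6R,7S,7aR)-2,4,7-trimethyloctahydro-1H-cyclopenta[c]pyridin-6-yl] (1S,2S,3S,4R)-2-ethenyl-4-[3-methoxy-4-(methoxymethoxy)phenyl]-1-methylcyclobutane-1,3-dicarboxylate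
Conditions: PPh3 (2.0 equiv), DIAD (2.0 equiv), THF/toluene, 0 → 40 °C
Reagents that add atoms: none
Why: Second Mitsunobu esterification with inversion at C6 of 43; it suits the hindered tertiary acid because the carboxylate oxygen attacks the alkoxyphosphonium rather than the alcohol attacking an activated acyl carbon.

Step 35
Reactants: 47 2,2,6-trimethyl-4H-1,3-dioxin-4-one; 48 2-(trimethylsilyl)ethanol
Product: 49 2-(trimethylsilyl)ethyl 3-oxobutanoate
Conditions: toluene, 110 °C (acetone distilled off)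
Reagents that add atoms: none
Why: Thermal retro-[4+2] of the dioxinone releases acetylketene, which the alcohol traps to give the acetoacetate (acetoacetylation).

Step 36
Reactants: 49
Product: 50 2-(trimethylsilyl)ethyl (E)-3-{[(trifluoromethyl)sulfonyl]oxy}but-2-enoate
Conditions: Tf2O, aqueous Me4NOH, hexane/toluene, 5 °C
Reagents that add atoms: trifluoromethanesulfonic anhydride, O=S(=O)(OS(=O)(=O)C(F)(F)F)C(F)(F)F
Why: O-Triflation of the β-keto ester enolate; the non-chelating tetramethylammonium counter-ion gives the E enol triflate (OTf trans to the ester).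

Step 37
Reactants: 46; 50
Product: 52 bis[(4R,4aS,6R,7S,7aR)-2,4,7-trimethyloctahydro-1H-cyclopenta[c]pyridin-6-yl] (1S,2S,3S,4R)-4-[3-methoxy-4-(methoxymethoxy)phenyl]-1-methyl-2-{(3E)-3-methyl-5-oxo-5-[2-(trimethylsilyl)ethoxy]pent-3-en-1-yl}cyclobutane-1,3-dicarboxylate, via B-alkyl-9-BBN adduct 51 (not isolated)
Conditions: 9-BBN (2.5 equiv), THF, 0 → 40 °C; then 50, Pd(dppf)Cl2 (5 mol%), 3 M aq K3PO4, DMF, rt → 50 °C
Reagents that add atoms: none
Why: Anti-Markovnikov hydroboration (excess 9-BBN, because the tertiary amines bind it reversibly) followed by B-alkyl Suzuki–Miyaura coupling, which retains the enol triflate geometry and so gives the E trisubstituted enoate.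

Step 38
Reactants: 52
Product: 53 bis[(4R,4aS,6R,7S,7aR)-2,4,7-trimethyloctahydro-1H-cyclopenta[c]pyridin-6-yl] (1S,2S,3S,4R)-2-[(3E)-4-carboxy-3-methylbut-3-en-1-yl]-4-[3-methoxy-4-(methoxymethoxy)phenyl]-1-methylcyclobutane-1,3-dicarboxylate
Conditions: Bu4NF (3 equiv), THF, 0 °C → rt; aqueous NH4Cl
Reagents that add atoms: none
Why: Fluoride-induced fragmentation of the 2-(trimethylsilyl)ethyl ester (β-elimination to ethene and Me3SiF) frees the side-chain acid without hydroxide, so the two incarvillyl esters, the E enoate and the MOM ether survive.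

Step 39
Reactants: 53; 43 (1.3 equiv)
Product: 54 bis[(4R,4aS,6R,7S,7aR)-2,4,7-trimethyloctahydro-1H-cyclopenta[c]pyridin-6-yl] (1S,2S,3S,4R)-4-[3-methoxy-4-(methoxymethoxy)phenyl]-1-methyl-2-[(3E)-3-methyl-5-oxo-5-{[(4R,4aS,6R,7S,7aR)-2,4,7-trimethyloctahydro-1H-cyclopenta[c]pyridin-6-yl]oxy}pent-3-en-1-yl]cyclobutane-1,3-dicarboxylate (MOM ether of the target)
Conditions: PPh3 (1.5 equiv), DIAD (1.5 equiv), THF, 0 °C → rt
Reagents that add atoms: none
Why: Third Mitsunobu esterification with inversion at C6 of 43; the unsaturated carboxylate is the nucleophile and the alkene geometry is not affected.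

Step 40
Reactants: 54
Product: 55 target CNP0251577.3
Conditions: CF3CO2H/CH2Cl2 (1:4), 0 °C → rt; aqueous NaHCO3
Reagents that add atoms: none
Why: Acid-catalysed cleavage of the aryl MOM acetal; the esters, the enoate and the protonated amines are inert.

## Compound list

1 | monomethyl fumarate | COC(=O)/C=C/C(=O)O | starting material
2 | 1,3-oxazolidin-2-one | O=C1NCCO1 | starting material
3 | (E)-4-methoxy-4-oxobut-2-enoic pivalic anhydride | COC(=O)/C=C/C(=O)OC(=O)C(C)(C)C | intermediate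
4 | methyl (E)-4-oxo-4-(2-oxo-1,3-oxazolidin-3-yl)but-2-enoate | COC(=O)/C=C/C(=O)N1CCOC1=O | intermediate
5 | 1,1-bis(methylsulfanyl)ethene | C=C(SC)SC | starting material
6 | methyl (1S,2S)-3,3-bis(methylsulfanyl)-2-(2-oxo-1,3-oxazolidine-3-carbonyl)cyclobutane-1-carboxylate (trans) | C1C(SC)(SC)[C@H](C(=O)N2CCOC2=O)[C@H]1C(=O)OC | intermediate
7 | methyl (1S,2S)-2-(hydroxymethyl)-3,3-bis(methylsulfanyl)cyclobutane-1-carboxylate (trans) | C1C(SC)(SC)[C@H](CO)[C@H]1C(=O)OC | intermediate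
8 | methyl (1R,2S)-2-(hydroxymethyl)-3,3-bis(methylsulfanyl)cyclobutane-1-carboxylate (cis) | C1C(SC)(SC)[C@H](CO)[C@@H]1C(=O)OC | intermediate
9 | (1R,5S)-6,6-bis(methylsulfanyl)-3-oxabicyclo[3.2.0]heptan-2-one | C1C(SC)(SC)[C@H]2[C@@H]1C(=O)OC2 | intermediate
10 | lithium enolate of 9 | [Li+].C1C(SC)(SC)[C@H]2C1=C([O-])OC2 | intermediate
11 | (1R,5S)-1-methyl-6,6-bis(methylsulfanyl)-3-oxabicyclo[3.2.0]heptan-2-one | C1C(SC)(SC)[C@H]2[C@]1(C)C(=O)OC2 | intermediate
12 | (1R,5S)-1-methyl-3-oxabicyclo[3.2.0]heptane-2,6-dione | C1C(=O)[C@H]2[C@]1(C)C(=O)OC2 | intermediate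
13 | (1R,5S)-6-(methoxymethylidene)-1-methyl-3-oxabicyclo[3.2.0]heptan-2-one, E/Z mixture | C1C(=COC)[C@H]2[C@]1(C)C(=O)OC2 | intermediate
14 | (1R,5S,6R)-1-methyl-2-oxo-3-oxabicyclo[3.2.0]heptane-6-carbaldehyde (6-exo) | C1[C@@H](C=O)[C@H]2[C@]1(C)C(=O)OC2 | intermediate
15 | (1R,5S,6R)-1-methyl-2-oxo-3-oxabicyclo[3.2.0]heptane-6-carboxylic acid | C1[C@@H](C(=O)O)[C@H]2[C@]1(C)C(=O)OC2 | intermediate
16 | quinolin-8-amine | Nc1cccc2cccnc12 | starting material
17 | (1R,5S,6R)-1-methyl-2-oxo-3-oxabicyclo[3.2.0]heptane-6-carbonyl chloride | C1[C@@H](C(=O)Cl)[C@H]2[C@]1(C)C(=O)OC2 | intermediate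
18 | (1R,5S,6R)-1-methyl-2-oxo-N-(quinolin-8-yl)-3-oxabicyclo[3.2.0]heptane-6-carboxamide | C1[C@@H](C(=O)Nc3cccc4cccnc34)[C@H]2[C@]1(C)C(=O)OC2 | intermediate
19 | 4-iodo-2-methoxyphenol | COc1cc(I)ccc1O | starting material
20 | 4-iodo-2-methoxy-1-(methoxymethoxy)benzene | COCOc1ccc(I)cc1OC | intermediate
21 | (1R,5S,6R,7R)-7-[3-methoxy-4-(methoxymethoxy)phenyl]-1-methyl-2-oxo-N-(quinolin-8-yl)-3-oxabicyclo[3.2.0]heptane-6-carboxamide (aryl cis to amide, both exo) | COc1cc([C@H]2[C@@H](C(=O)Nc4cccc5cccnc45)[C@H]3[C@]2(C)C(=O)OC3)ccc1OCOC | intermediate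
22 | lithium (1R,2S,3R,4R)-2-(hydroxymethyl)-4-[3-methoxy-4-(methoxymethoxy)phenyl]-1-methyl-3-[(quinolin-8-yl)carbamoyl]cyclobutane-1-carboxylate | [Li+].COc1cc([C@H]2[C@@H](C(=O)Nc3cccc4cccnc34)[C@H](CO)[C@]2(C)C(=O)[O-])ccc1OCOC | intermediate
23 | prop-2-en-1-yl (1R,2S,3R,4R)-2-(hydroxymethyl)-4-[3-methoxy-4-(methoxymethoxy)phenyl]-1-methyl-3-[(quinolin-8-yl)carbamoyl]cyclobutane-1-carboxylate | COc1cc([C@H]2[C@@H](C(=O)Nc3cccc4cccnc34)[C@H](CO)[C@]2(C)C(=O)OCC=C)ccc1OCOC | intermediate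
24 | prop-2-en-1-yl (1R,2S,3R,4R)-2-formyl-4-[3-methoxy-4-(methoxymethoxy)phenyl]-1-methyl-3-[(quinolin-8-yl)carbamoyl]cyclobutane-1-carboxylate | COc1cc([C@H]2[C@@H](C(=O)Nc3cccc4cccnc34)[C@H](C=O)[C@]2(C)C(=O)OCC=C)ccc1OCOC | intermediate
25 | prop-2-en-1-yl (1S,2S,3S,4R)-2-ethenyl-4-[3-methoxy-4-(methoxymethoxy)phenyl]-1-methyl-3-[(quinolin-8-yl)carbamoyl]cyclobutane-1-carboxylate | COc1cc([C@H]2[C@@H](C(=O)Nc3cccc4cccnc34)[C@H](C=C)[C@]2(C)C(=O)OCC=C)ccc1OCOC | intermediate
26 | prop-2-en-1-yl (1S,2S,3S,4R)-3-[(tert-butoxycarbonyl)(quinolin-8-yl)carbamoyl]-2-ethenyl-4-[3-methoxy-4-(methoxymethoxy)phenyl]-1-methylcyclobutane-1-carboxylate | COc1cc([C@H]2[C@@H](C(=O)N(C(=O)OC(C)(C)C)c3cccc4cccnc34)[C@H](C=C)[C@]2(C)C(=O)OCC=C)ccc1OCOC | intermediate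
27 | lithium (1S,2S,3S,4R)-2-ethenyl-4-[3-methoxy-4-(methoxymethoxy)phenyl]-3-methyl-3-[(prop-2-en-1-yloxy)carbonyl]cyclobutane-1-carboperoxoate | [Li+].COc1cc([C@H]2[C@@H](C(=O)O[O-])[C@H](C=C)[C@]2(C)C(=O)OCC=C)ccc1OCOC | intermediate
28 | 1-(prop-2-en-1-yl) hydrogen (1S,2S,3S,4R)-2-ethenyl-4-[3-methoxy-4-(methoxymethoxy)phenyl]-1-methylcyclobutane-1,3-dicarboxylate (free acid at C3) | COc1cc([C@H]2[C@@H](C(=O)O)[C@H](C=C)[C@]2(C)C(=O)OCC=C)ccc1OCOC | intermediate
29 | cis-cyclopent-4-ene-1,3-diyl diacetate (meso) | CC(=O)O[C@@H]1C=C[C@H](OC(C)=O)C1 | starting material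
30 | (1R,4S)-4-hydroxycyclopent-2-en-1-yl acetate | O[C@@H]1C=C[C@H](OC(C)=O)C1 | intermediate
31 | (1R,4S)-4-[(tert-butyldimethylsilyl)oxy]cyclopent-2-en-1-yl acetate | CC(C)(C)[Si](C)(C)O[C@@H]1C=C[C@H](OC(C)=O)C1 | intermediate
32 | (1R,4S)-4-[(tert-butyldimethylsilyl)oxy]cyclopent-2-en-1-ol | CC(C)(C)[Si](C)(C)O[C@@H]1C=C[C@H](O)C1 | intermediate
33 | (S)-4-[(tert-butyldimethylsilyl)oxy]cyclopent-2-en-1-one | CC(C)(C)[Si](C)(C)O[C@@H]1C=CC(=O)C1 | intermediate
34 | tert-butyldimethyl{[(1S,2S)-2-methyl-4-[(trimethylsilyl)oxy]cyclopent-3-en-1-yl]oxy}silane (trans) | CC(C)(C)[Si](C)(C)O[C@H]1CC(O[Si](C)(C)C)=C[C@@H]1C | intermediate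
35 | (2R,3S,4S)-4-[(tert-butyldimethylsilyl)oxy]-2-(hydroxymethyl)-3-methylcyclopentan-1-one (all trans) | CC(C)(C)[Si](C)(C)O[C@H]1CC(=O)[C@@H](CO)[C@@H]1C | intermediate
36 | (1R,2R,3S,4S)-4-[(tert-butyldimethylsilyl)oxy]-2-(hydroxymethyl)-3-methylcyclopentan-1-ol | CC(C)(C)[Si](C)(C)O[C@H]1C[C@@H](O)[C@@H](CO)[C@@H]1C | intermediate
37 | [(1R,2R,4S,5S)-4-[(tert-butyldimethylsilyl)oxy]-2-hydroxy-5-methylcyclopentyl]methyl 4-methylbenzenesulfonate | CC(C)(C)[Si](C)(C)O[C@H]1C[C@@H](O)[C@@H](COS(=O)(=O)c2ccc(C)cc2)[C@@H]1C | intermediate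
38 | [(1R,4S,5S)-4-[(tert-butyldimethylsilyl)oxy]-5-methylcyclopent-2-en-1-yl]methyl 4-methylbenzenesulfonate | CC(C)(C)[Si](C)(C)O[C@H]1C=C[C@@H](COS(=O)(=O)c2ccc(C)cc2)[C@@H]1C | intermediate
39 | 1-[(1R,4S,5S)-4-[(tert-butyldimethylsilyl)oxy]-5-methylcyclopent-2-en-1-yl]-N-methylmethanamine | CC(C)(C)[Si](C)(C)O[C@H]1C=C[C@@H](CNC)[C@@H]1C | intermediate
40 | 2-bromo-N-{[(1R,4S,5S)-4-[(tert-butyldimethylsilyl)oxy]-5-methylcyclopent-2-en-1-yl]methyl}-N-methylprop-2-en-1-amine | CC(C)(C)[Si](C)(C)O[C@H]1C=C[C@@H](CN(C)CC(Br)=C)[C@@H]1C | intermediate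
41 | (4aR,6S,7S,7aR)-6-[(tert-butyldimethylsilyl)oxy]-2,7-dimethyl-4-methylideneoctahydro-1H-cyclopenta[c]pyridine (cis-fused) | CC(C)(C)[Si](C)(C)O[C@H]1C[C@@H]2[C@@H](CN(C)CC2=C)[C@@H]1C | intermediate
42 | (4R,4aS,6S,7S,7aR)-6-[(tert-butyldimethylsilyl)oxy]-2,4,7-trimethyloctahydro-1H-cyclopenta[c]pyridine | CC(C)(C)[Si](C)(C)O[C@H]1C[C@@H]2[C@@H](CN(C)C[C@@H]2C)[C@@H]1C | intermediate
43 | (4R,4aS,6S,7S,7aR)-2,4,7-trimethyloctahydro-1H-cyclopenta[c]pyridin-6-ol (6-epi-incarvilline) | O[C@H]1C[C@@H]2[C@@H](CN(C)C[C@@H]2C)[C@@H]1C | intermediate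
44 | 1-(prop-2-en-1-yl) 3-[(4R,4aS,6R,7S,7aR)-2,4,7-trimethyloctahydro-1H-cyclopenta[c]pyridin-6-yl] (1S,2S,3S,4R)-2-ethenyl-4-[3-methoxy-4-(methoxymethoxy)phenyl]-1-methylcyclobutane-1,3-dicarboxylate | COc1cc([C@H]2[C@@H](C(=O)O[C@@H]3C[C@@H]4[C@@H](CN(C)C[C@@H]4C)[C@@H]3C)[C@H](C=C)[C@]2(C)C(=O)OCC=C)ccc1OCOC | intermediate
45 | 3-[(4R,4aS,6R,7S,7aR)-2,4,7-trimethyloctahydro-1H-cyclopenta[c]pyridin-6-yl] hydrogen (1S,2S,3S,4R)-2-ethenyl-4-[3-methoxy-4-(methoxymethoxy)phenyl]-1-methylcyclobutane-1,3-dicarboxylate (free acid at C1) | COc1cc([C@H]2[C@@H](C(=O)O[C@@H]3C[C@@H]4[C@@H](CN(C)C[C@@H]4C)[C@@H]3C)[C@H](C=C)[C@]2(C)C(=O)O)ccc1OCOC | intermediate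
46 | bis[(4R,4aS,6R,7S,7aR)-2,4,7-trimethyloctahydro-1H-cyclopenta[c]pyridin-6-yl] (1S,2S,3S,4R)-2-ethenyl-4-[3-methoxy-4-(methoxymethoxy)phenyl]-1-methylcyclobutane-1,3-dicarboxylate | COc1cc([C@H]2[C@@H](C(=O)O[C@@H]3C[C@@H]4[C@@H](CN(C)C[C@@H]4C)[C@@H]3C)[C@H](C=C)[C@]2(C)C(=O)O[C@@H]2C[C@@H]3[C@@H](CN(C)C[C@@H]3C)[C@@H]2C)ccc1OCOC | intermediate
47 | 2,2,6-trimethyl-4H-1,3-dioxin-4-one | CC1=CC(=O)OC(C)(C)O1 | starting material
48 | 2-(trimethylsilyl)ethanol | C[Si](C)(C)CCO | starting material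
49 | 2-(trimethylsilyl)ethyl 3-oxobutanoate | CC(=O)CC(=O)OCC[Si](C)(C)C | intermediate
50 | 2-(trimethylsilyl)ethyl (E)-3-{[(trifluoromethyl)sulfonyl]oxy}but-2-enoate | C/C(OS(=O)(=O)C(F)(F)F)=C\C(=O)OCC[Si](C)(C)C | intermediate
51 | bis[(4R,4aS,6R,7S,7aR)-2,4,7-trimethyloctahydro-1H-cyclopenta[c]pyridin-6-yl] (1S,2S,3S,4R)-2-[2-(9-borabicyclo[3.3.1]nonan-9-yl)ethyl]-4-[3-methoxy-4-(methoxymethoxy)phenyl]-1-methylcyclobutane-1,3-dicarboxylate | COc1cc([C@H]2[C@@H](C(=O)O[C@@H]3C[C@@H]4[C@@H](CN(C)C[C@@H]4C)[C@@H]3C)[C@H](CCB3C4CCCC3CCC4)[C@]2(C)C(=O)O[C@@H]2C[C@@H]3[C@@H](CN(C)C[C@@H]3C)[C@@H]2C)ccc1OCOC | intermediate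
52 | bis[(4R,4aS,6R,7S,7aR)-2,4,7-trimethyloctahydro-1H-cyclopenta[c]pyridin-6-yl] (1S,2S,3S,4R)-4-[3-methoxy-4-(methoxymethoxy)phenyl]-1-methyl-2-{(3E)-3-methyl-5-oxo-5-[2-(trimethylsilyl)ethoxy]pent-3-en-1-yl}cyclobutane-1,3-dicarboxylate | COc1cc([C@H]2[C@@H](C(=O)O[C@@H]3C[C@@H]4[C@@H](CN(C)C[C@@H]4C)[C@@H]3C)[C@H](CC/C(C)=C/C(=O)OCC[Si](C)(C)C)[C@]2(C)C(=O)O[C@@H]2C[C@@H]3[C@@H](CN(C)C[C@@H]3C)[C@@H]2C)ccc1OCOC | intermediate
53 | bis[(4R,4aS,6R,7S,7aR)-2,4,7-trimethyloctahydro-1H-cyclopenta[c]pyridin-6-yl] (1S,2S,3S,4R)-2-[(3E)-4-carboxy-3-methylbut-3-en-1-yl]-4-[3-methoxy-4-(methoxymethoxy)phenyl]-1-methylcyclobutane-1,3-dicarboxylate | COc1cc([C@H]2[C@@H](C(=O)O[C@@H]3C[C@@H]4[C@@H](CN(C)C[C@@H]4C)[C@@H]3C)[C@H](CC/C(C)=C/C(=O)O)[C@]2(C)C(=O)O[C@@H]2C[C@@H]3[C@@H](CN(C)C[C@@H]3C)[C@@H]2C)ccc1OCOC | intermediate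
54 | MOM ether of the target: 53 with the side-chain acid also esterified by the (4R,4aS,6R,7S,7aR)-2,4,7-trimethyloctahydro-1H-cyclopenta[c]pyridin-6-yl group | COc1cc([C@H]2[C@@H](C(=O)O[C@@H]3C[C@@H]4[C@@H](CN(C)C[C@@H]4C)[C@@H]3C)[C@H](CC/C(C)=C/C(=O)O[C@@H]3C[C@@H]4[C@@H](CN(C)C[C@@H]4C)[C@@H]3C)[C@]2(C)C(=O)O[C@@H]2C[C@@H]3[C@@H](CN(C)C[C@@H]3C)[C@@H]2C)ccc1OCOC | intermediate
55 | CNP0251577.3 (cyclobutane 1S,2S,3S,4R numbered from the methyl-bearing carbon; each amino alcohol 4R,4aS,6R,7S,7aR; side chain E; free 4-hydroxy-3-methoxyphenyl) | COc1cc([C@H]2[C@@H](C(=O)O[C@@H]3C[C@@H]4[C@@H](CN(C)C[C@@H]4C)[C@@H]3C)[C@H](CC/C(C)=C/C(=O)O[C@@H]3C[C@@H]4[C@@H](CN(C)C[C@@H]4C)[C@@H]3C)[C@]2(C)C(=O)O[C@@H]2C[C@@H]3[C@@H](CN(C)C[C@@H]3C)[C@@H]2C)ccc1O | target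

## Step count and weak points

Total: 40 steps. Longest linear sequence: 23 steps (steps 1–10, 12–17, 32–34, 37–40).

Three steps most likely to fail:

Step 12 (C–H arylation next to the quaternary carbon). The C7–H is flanked by the methyl-bearing ring-fusion carbon, so palladation may be slow.

Step 13 (lactone opening and allylation). The γ-hydroxy allyl ester 23 may relactonise, with loss of allyl alcohol, before it is oxidised. The fallback sets out from 21 and comes back at 24. The lactone of 21 is opened by SN2 attack of PhSNa at the O–CH2 carbon (DMF, 110 °C) to give the phenylthio acid F1. This is alkylated (Cs2CO3, allyl bromide, DMF, rt) to the allyl ester F2 and oxidised (NaIO4, aqueous MeOH) to the sulfoxide F3. A Pummerer rearrangement ((CF3CO)2O, 2,6-lutidine, CH2Cl2, 0 °C; then aqueous NaHCO3) gives aldehyde 24 without ever passing through a free hydroxy ester. Its own risk is transient N-trifluoroacetylation of the amide, which the bicarbonate work-up should reverse.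

Step 34 (Mitsunobu at the tertiary acid). The zwitterionic amino acid 45 carries its free carboxyl on a quaternary carbon, and the esterification may stall. The fallback sets out from 43 and 45 and comes back at 46. 43 is converted (MsCl, Et3N, CH2Cl2, 0 °C) into the mesylate F4, and 45 is converted with Cs2CO3 in DMF into the caesium carboxylate F5. Heating F5 with F4 (1.5 equiv, DMF, 50 °C) forms the ester by carboxylate SN2 displacement with the same inversion at C6.

## Further compounds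

F1 | step 13 | free carboxylic acid corresponding to 22 with CH2SPh in place of CH2OH | COc1cc([C@H]2[C@@H](C(=O)Nc3cccc4cccnc34)[C@H](CSc3ccccc3)[C@]2(C)C(=O)O)ccc1OCOC
F2 | step 13 | allyl ester of F1 (23 with CH2SPh in place of CH2OH) | COc1cc([C@H]2[C@@H](C(=O)Nc3cccc4cccnc34)[C@H](CSc3ccccc3)[C@]2(C)C(=O)OCC=C)ccc1OCOC
F3 | step 13 | sulfoxide of F2 (mixture at sulfur) | COc1cc([C@H]2[C@@H](C(=O)Nc3cccc4cccnc34)[C@H](CS(=O)c3ccccc3)[C@]2(C)C(=O)OCC=C)ccc1OCOC
F4 | step 34 | (4R,4aS,6S,7S,7aR)-2,4,7-trimethyloctahydro-1H-cyclopenta[c]pyridin-6-yl methanesulfonate | CS(=O)(=O)O[C@H]1C[C@@H]2[C@@H](CN(C)C[C@@H]2C)[C@@H]1C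
F5 | step 34 | caesium salt of 45 | [Cs+].COc1cc([C@H]2[C@@H](C(=O)O[C@@H]3C[C@@H]4[C@@H](CN(C)C[C@@H]4C)[C@@H]3C)[C@H](C=C)[C@]2(C)C(=O)[O-])ccc1OCOC
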